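**Plan**

- Numbering: ring C-1 (C=O), C-2 (bears CH2OAc), C-3 (=CH), C-4 (CHOH), C-5 (quaternary oxirane C), C-6 (oxirane CH); side chain C-1′ to C-12′.
- Retrosynthetic cuts, in order: acetonide/TBS; C-2–CH2OAc (Morita–Baylis–Hillman) and C-2=C-3; C-4′=C-5′ (HWE); C-2′=C-3′ (Wittig); then C-3–C-4 and C-5–C-6 together (the O–C-6 oxirane bond closes in the same pot); C-1′–C-2′ (hydrazone alkylation).
- Enabling feature: C-5 sits between the carbinol carbons C-4 and C-1′, so C-4/C-5/C-1′ is a masked dihydroxyacetone. Tying O-4 and O-1′ into a 1,3-dioxan-5-one ring (absent from the target, removed in the last step) makes C-4 a nucleophilic α-carbon and C-5 a ketone, which matches C-3 (vinyl terminus) and C-6 (ClCH2) of chloromethyl vinyl ketone.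
- Forward order: dioxanone → C-1′ stereocentre → one-pot Michael/aldol/SN2 annulation closes the cyclohexanone and the oxirane onto the dioxane → side chain by two olefinations → enone, CH2OAc → deprotection.
- Stereochemistry: C-1′ from the SAMP auxiliary; C-4, C-5 and C-6 relayed from C-1′ through the dioxanone ring during the annulation; 2′E from a stabilised-ylide Wittig, 4′E from HWE, 6′E from geranyl bromide, 10′Z from Still–Gennari.

Key step: step 6

Remark: the given structure has C-10′=C-11′ as Z (CH2OH cis to C-9′) and the route is built for that geometry; SAMP, (chloromethoxy)triisopropylsilane and 2-(triphenylphosphoranylidene)propanal are taken as purchasable.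

**Route**

Step 1
Reactants: 1 2,2-dimethyl-1,3-dioxan-5-one; 2 (S)-1-amino-2-(methoxymethyl)pyrrolidine (SAMP)
Product: 3 SAMP hydrazone of 1
Conditions: cyclohexane, 60 °C, removal of water
Reagents that add atoms: SAMP, COC[C@@H]1CCCN1N
Why: Condensation of the ketone with the N-amino auxiliary (hydrazone formation) prepares the azaenolate precursor; no new stereocentre.

Step 2
Reactants: 3 SAMP hydrazone; 4 (chloromethoxy)triisopropylsilane
Product: 5 α-(triisopropylsilyloxymethyl) SAMP hydrazone
Conditions: t-BuLi, THF, −78 °C; then 4, −100 → −78 °C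
Reagents that add atoms: (chloromethoxy)triisopropylsilane, ClCO[Si](C(C)C)(C(C)C)C(C)C
Why: Enders SAMP-hydrazone α-alkylation: the chelated lithium azaenolate should take the reactive chloromethyl ether on the face left open by the methoxymethylpyrrolidine, which sets C-1′.

Step 3
Reactants: 5 alkylated hydrazone; 6 water
Product: 7 (S)-2,2-dimethyl-4-[(triisopropylsilyloxy)methyl]-1,3-dioxan-5-one
Conditions: sat. aq. oxalic acid, Et2O, rt
Reagents that add atoms: water, O
Why: Two-phase acidic hydrazone hydrolysis should free the ketone without epimerising the α-alkoxy centre and should leave the acetonide and the silyl ether intact.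

Step 4
Reactants: 7 ketone; 8 chlorotrimethylsilane
Product: 9 trimethylsilyl enol ether of 7 (double bond toward the unsubstituted α-carbon)
Conditions: LDA, Me3SiCl (in situ), THF, −78 °C
Reagents that add atoms: chlorotrimethylsilane, C[Si](C)(C)Cl
Why: Kinetic deprotonation at the unsubstituted α-CH2 (less hindered than C-1′–H) with in situ O-silylation should give the regiodefined silyl enol ether (kinetic enolate trapping).

Step 5
Reactants: 10 chloroacetyl chloride; 11 trimethyl(vinyl)silane
Product: 12 1-chlorobut-3-en-2-one (chloromethyl vinyl ketone)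
Conditions: AlCl3, CH2Cl2, −30 °C
Reagents that add atoms: none
Why: Friedel–Crafts acylation of the vinylsilane with ipso substitution (β-silyl cation, loss of Me3SiCl) should deliver the vinyl ketone directly.

Step 6
Reactants: 9 silyl enol ether; 12 chloromethyl vinyl ketone
Product: 15 acetonide-bridged 5,6-epoxycyclohexanone, via Michael adduct silyl enol ether 13 (not isolated), via anti chlorohydrin 14 (not isolated)
Conditions: HNTf2 (2 mol %), CH2Cl2, −78 °C; then Bu4NF, THF, −78 → 0 °C (one pot)
Reagents that add atoms: none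
Why: Proposed new method: a silyl-triflimide-catalysed Mukaiyama–Michael addition joins C-4 of the dioxin enol ether to C-3 of the vinyl ketone, then fluoride unmasks the enolate, which equilibrates to the more acidic α-chloro position (C-6) and adds to the strongly electrophilic dioxanone carbonyl C-5, after which the alkoxide displaces chloride; the closest known reaction types are the Robinson annulation in its Mukaiyama–Michael form, the intramolecular Darzens condensation and the amine-catalysed domino Michael/aldol/SN2 epoxide formation from γ-chloro-β-keto esters and enals, but their merger as a [4+2] epoxy-annulation of a ketone donor with an α′-chloro vinyl ketone has not been shown. The carbocycle closes by a 6-(enolexo)-exo-trig aldol addition and the oxirane by a 3-exo-tet SN2 displacement. C-4 should be set in the Michael stage by attack anti to the pseudo-axial CH2OTIPS group at C-1′ (trans-4,6-disubstituted dioxanone, as in the trans-selective α,α′-bisalkylation of dioxanone hydrazones); C-5 by axial attack of the tethered enolate on the dioxanone carbonyl from the face opposite that group (cis ring fusion, oxirane oxygen syn to CH2OTIPS and anti to O-4); and C-6 by the invertive ring closure, which only the anti chlorohydrin can undergo while its epimer re-equilibrates by enolisation or retro-aldol. The step needs C–C formation at the vinyl terminus and not at CH2Cl, and aldol closure in preference to Favorskii contraction or cyclopentanone-forming alkylation; the first is secured by running the Michael stage under Lewis acid with no free enolate, the second by the higher acidity of the ClCH2 protons, the activated 1,3-dioxygenated ketone and the low temperature.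

Step 7
Reactants: 15 epoxy ketone
Product: 16 primary alcohol (CH2OH on C-1′)
Conditions: HF·pyridine, pyridine, THF, 0 °C → rt
Reagents that add atoms: none
Why: Fluoride-mediated silyl ether cleavage under buffered conditions should spare the acetonide and the epoxy ketone.

Step 8
Reactants: 16 primary alcohol
Product: 17 aldehyde (C-2′ as CHO)
Conditions: Dess–Martin periodinane, NaHCO3, CH2Cl2, 0 °C → rt
Reagents that add atoms: none
Why: Buffered Dess–Martin oxidation should give the α-alkoxy aldehyde without epimerising C-1′.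

Step 9
Reactants: 17 aldehyde; 18 2-(triphenylphosphoranylidene)propanal
Product: 19 (2′E)-enal (C-4′ as CHO)
Conditions: toluene, 80 °C
Reagents that add atoms: 2-(triphenylphosphoranylidene)propanal, CC(C=O)=P(c1ccccc1)(c1ccccc1)c1ccccc1
Why: Wittig olefination with the stabilised α-methyl ylide should react only with the aldehyde, not the ring ketone, and give the (E)-trisubstituted enal.

Step 10
Reactants: 20 geranyl bromide; 21 triethyl phosphite
Product: 22 diethyl geranylphosphonate
Conditions: neat, 130 °C
Reagents that add atoms: triethyl phosphite, CCOP(OCC)OCC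
Why: Michaelis–Arbuzov reaction of the primary allylic bromide; the (E)-alkene (future 6′E) is carried over unchanged.

Step 11
Reactants: 22 diethyl geranylphosphonate; 23 3-chloroperbenzoic acid
Product: 24 6,7-epoxide of 22 (racemic at the oxirane CH)
Conditions: CH2Cl2, 0 °C
Reagents that add atoms: 3-chloroperbenzoic acid, OOC(=O)c1cccc(Cl)c1
Why: Prilezhaev epoxidation should select the remote, more electron-rich trisubstituted alkene over the one deactivated by the allylic phosphonate.

Step 12
Reactants: 24 epoxide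
Product: 25 diethyl [(E)-3-methyl-6-oxohex-2-enyl]phosphonate
Conditions: H5IO6, THF/Et2O, 0 °C
Reagents that add atoms: none
Why: Periodic acid opens the epoxide to the glycol and cleaves it (Malaprade cleavage) to the aldehyde that becomes C-10′.

Step 13
Reactants: 25 aldehyde; 26 ethyl 2-[bis(2,2,2-trifluoroethoxy)phosphoryl]propanoate
Product: 27 (2Z,6E)-ethyl 8-(diethoxyphosphoryl)-2,6-dimethylocta-2,6-dienoate
Conditions: KHMDS, 18-crown-6, THF, −78 °C
Reagents that add atoms: ethyl 2-[bis(2,2,2-trifluoroethoxy)phosphoryl]propanoate, CCOC(=O)C(C)P(=O)(OCC(F)(F)F)OCC(F)(F)F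
Why: Still–Gennari olefination should give the (Z)-α-methyl enoate by kinetic elimination from the trifluoroethyl phosphonate adduct, which sets 10′Z.

Step 14
Reactants: 27 (Z)-enoate
Product: 28 (Z)-allylic alcohol (C-12′ OH)
Conditions: DIBAL-H, CH2Cl2, −78 °C
Reagents that add atoms: none
Why: DIBAL-H 1,2-reduction of the enoate; the phosphonate ester is inert at low temperature and the alkene geometry is retained.

Step 15
Reactants: 28 allylic alcohol; 29 tert-butyldimethylsilyl chloride
Product: 30 TBS-protected allylic phosphonate (C-5′ to C-12′ fragment)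
Conditions: imidazole, DMF, rt
Reagents that add atoms: tert-butyldimethylsilyl chloride, CC(C)(C)[Si](C)(C)Cl
Why: Standard silylation of the primary alcohol so that the phosphonate can be deprotonated cleanly.

Step 16
Reactants: 19 enal; 30 allylic phosphonate
Product: 31 (2′E,4′E,6′E,10′Z)-triene ketone
Conditions: LiHMDS, THF, −78 °C; then 19, −78 → −20 °C
Reagents that add atoms: none
Why: Horner–Wadsworth–Emmons olefination with the lithiated allylic phosphonate: the aldehyde should react far faster than the hindered ring ketone, and equilibration of the adducts should give the (4′E)-alkene.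

Step 17
Reactants: 31 triene ketone; 32 benzeneselenenyl chloride
Product: 34 cyclohex-2-enone, via α-phenylselanyl ketone 33 (not isolated)
Conditions: LDA, THF, −78 °C; PhSeCl; then H2O2, pyridine, CH2Cl2, 0 °C
Reagents that add atoms: none
Why: α-Selenenylation at the only enolisable position (C-2; C-6 is an oxirane carbon) followed by selenoxide syn-elimination, which can only remove H-3, should give the 2-ene.

Step 18
Reactants: 34 enone; 35 formaldehyde
Product: 36 2-(hydroxymethyl)enone
Conditions: aq. HCHO, DMAP (cat.), THF/H2O, rt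
Reagents that add atoms: formaldehyde, C=O
Why: Morita–Baylis–Hillman reaction: DMAP adds reversibly to C-3, the enolate is trapped by formaldehyde at C-2 and the catalyst is expelled, so no strong base is needed.

Step 19
Reactants: 36 allylic alcohol; 37 acetic anhydride
Product: 38 acetate
Conditions: pyridine, CH2Cl2, 0 °C
Reagents that add atoms: acetic anhydride, CC(=O)OC(C)=O
Why: O-Acetylation of the only free hydroxyl group; no nucleophilic catalyst is used, to avoid SN2′ attack on the allylic acetate.

Step 20
Reactants: 38 protected acetate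
Product: 39 CNP0305847.1
Conditions: AcOH/THF/H2O (3:1:1), rt → 35 °C
Reagents that add atoms: none
Why: Mild aqueous acid hydrolysis should remove the strained acetonide of the anti-1,3-diol and the primary allylic TBS ether while the allylic acetate, the oxirane and the triene are left alone.

**Compound list**

1 | 2,2-dimethyl-1,3-dioxan-5-one | CC1(C)OCC(=O)CO1 | starting material
2 | (S)-1-amino-2-(methoxymethyl)pyrrolidine (SAMP) | COC[C@@H]1CCCN1N | starting material
3 | SAMP hydrazone of 1 | COC[C@@H]1CCCN1N=C1COC(C)(C)OC1 | intermediate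
4 | (chloromethoxy)triisopropylsilane | ClCO[Si](C(C)C)(C(C)C)C(C)C | starting material
5 | SAMP hydrazone of ketone 7 (CH2OTIPS on the dioxane carbon next to C=N, the future C-1′, configured as in the SMILES) | COC[C@@H]1CCCN1N=C1COC(C)(C)O[C@H]1CO[Si](C(C)C)(C(C)C)C(C)C | intermediate
6 | water | O | starting material
7 | (S)-2,2-dimethyl-4-[(triisopropylsilyloxy)methyl]-1,3-dioxan-5-one | CC1(C)OCC(=O)[C@@H](O1)CO[Si](C(C)C)(C(C)C)C(C)C | intermediate
8 | chlorotrimethylsilane | C[Si](C)(C)Cl | starting material
9 | (S)-2,2-dimethyl-4-[(triisopropylsilyloxy)methyl]-5-(trimethylsilyloxy)-4H-1,3-dioxin | CC1(C)OC=C(O[Si](C)(C)C)[C@@H](O1)CO[Si](C(C)C)(C(C)C)C(C)C | intermediate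
10 | chloroacetyl chloride | ClCC(Cl)=O | starting material
11 | trimethyl(vinyl)silane | C=C[Si](C)(C)C | starting material
12 | 1-chlorobut-3-en-2-one | C=CC(=O)CCl | intermediate
13 | Michael adduct as silyl enol ether: trans-4,6-disubstituted dioxan-5-one with a 4-chloro-3-(trimethylsilyloxy)but-2-enyl chain on the future C-4 and CH2OTIPS on C-1′ (enol ether geometry undefined) | ClCC(O[Si](C)(C)C)=CC[C@H](O1)C(=O)[C@@H](OC1(C)C)CO[Si](C(C)C)(C(C)C)C(C)C | intermediate
14 | anti chlorohydrin: cis-fused acetonide-bridged 6-chloro-5-hydroxycyclohexanone (Cl on C-6 trans to OH on C-5) | C1C[C@H](O3)[C@](O)([C@@H](OC3(C)C)CO[Si](C(C)C)(C(C)C)C(C)C)[C@H](Cl)C1=O | intermediate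
15 | epoxy ketone: 5,6-epoxycyclohexan-1-one with O-4 and O-1′ bridged as acetonide (cis-fused 1,3-dioxane), CH2OTIPS on C-1′; C-4, C-5, C-6, C-1′ as in the target | C1C[C@H](O3)[C@@]2([C@@H](OC3(C)C)CO[Si](C(C)C)(C(C)C)C(C)C)O[C@H]2C1=O | intermediate
16 | primary alcohol from 15 (CH2OH on C-1′) | C1C[C@H](O3)[C@@]2([C@@H](OC3(C)C)CO)O[C@H]2C1=O | intermediate
17 | aldehyde (C-2′ = CHO) | C1C[C@H](O3)[C@@]2([C@@H](OC3(C)C)C=O)O[C@H]2C1=O | intermediate
18 | 2-(triphenylphosphoranylidene)propanal | CC(C=O)=P(c1ccccc1)(c1ccccc1)c1ccccc1 | starting material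
19 | (2′E)-3′-methyl enal (C-4′ = CHO) | C1C[C@H](O3)[C@@]2([C@@H](OC3(C)C)/C=C(C)/C=O)O[C@H]2C1=O | intermediate
20 | geranyl bromide | CC(C)=CCC/C(C)=C/CBr | starting material
21 | triethyl phosphite | CCOP(OCC)OCC | starting material
22 | diethyl [(2E)-3,7-dimethylocta-2,6-dienyl]phosphonate | CCOP(=O)(OCC)C/C=C(\C)CCC=C(C)C | intermediate
23 | 3-chloroperbenzoic acid | OOC(=O)c1cccc(Cl)c1 | starting material
24 | diethyl [(2E)-6,7-epoxy-3,7-dimethyloct-2-enyl]phosphonate (racemic) | CCOP(=O)(OCC)C/C=C(\C)CCC1OC1(C)C | intermediate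
25 | diethyl [(2E)-3-methyl-6-oxohex-2-enyl]phosphonate | CCOP(=O)(OCC)C/C=C(\C)CCC=O | intermediate
26 | ethyl 2-[bis(2,2,2-trifluoroethoxy)phosphoryl]propanoate | CCOC(=O)C(C)P(=O)(OCC(F)(F)F)OCC(F)(F)F | starting material
27 | ethyl (2Z,6E)-8-(diethoxyphosphoryl)-2,6-dimethylocta-2,6-dienoate | CCOP(=O)(OCC)C/C=C(\C)CC/C=C(/C)C(=O)OCC | intermediate
28 | diethyl [(2E,6Z)-8-hydroxy-3,7-dimethylocta-2,6-dienyl]phosphonate | CCOP(=O)(OCC)C/C=C(\C)CC/C=C(/C)CO | intermediate
29 | tert-butyldimethylsilyl chloride | CC(C)(C)[Si](C)(C)Cl | starting material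
30 | diethyl [(2E,6Z)-8-(tert-butyldimethylsilyloxy)-3,7-dimethylocta-2,6-dienyl]phosphonate | CCOP(=O)(OCC)C/C=C(\C)CC/C=C(/C)CO[Si](C)(C)C(C)(C)C | intermediate
31 | triene ketone: 15 skeleton carrying the full (2′E,4′E,6′E,10′Z) side chain, 12′-OTBS | C1C[C@H](O3)[C@@]2([C@@H](OC3(C)C)/C=C(C)/C=C/C=C(\C)CC/C=C(/C)CO[Si](C)(C)C(C)(C)C)O[C@H]2C1=O | intermediate
32 | benzeneselenenyl chloride | Cl[Se]c1ccccc1 | starting material
33 | 2-(phenylselanyl) ketone from 31 (C-2 epimers) | c1ccccc1[Se]C1C[C@H](O3)[C@@]2([C@@H](OC3(C)C)/C=C(C)/C=C/C=C(\C)CC/C=C(/C)CO[Si](C)(C)C(C)(C)C)O[C@H]2C1=O | intermediate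
34 | enone (C-2=C-3), acetonide and 12′-OTBS in place | C1=C[C@H](O3)[C@@]2([C@@H](OC3(C)C)/C=C(C)/C=C/C=C(\C)CC/C=C(/C)CO[Si](C)(C)C(C)(C)C)O[C@H]2C1=O | intermediate
35 | formaldehyde | C=O | starting material
36 | 2-(hydroxymethyl)enone | OCC1=C[C@H](O3)[C@@]2([C@@H](OC3(C)C)/C=C(C)/C=C/C=C(\C)CC/C=C(/C)CO[Si](C)(C)C(C)(C)C)O[C@H]2C1=O | intermediate
37 | acetic anhydride | CC(=O)OC(C)=O | starting material
38 | 2-(acetoxymethyl)enone, acetonide and 12′-OTBS in place | CC(=O)OCC1=C[C@H](O3)[C@@]2([C@@H](OC3(C)C)/C=C(C)/C=C/C=C(\C)CC/C=C(/C)CO[Si](C)(C)C(C)(C)C)O[C@H]2C1=O | intermediate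
39 | CNP0305847.1, [(1R,5S,6R)-6-[(1S,2E,4E,6E,10Z)-1,12-dihydroxy-3,7,11-trimethyldodeca-2,4,6,10-tetraen-1-yl]-5-hydroxy-2-oxo-7-oxabicyclo[4.1.0]hept-3-en-3-yl]methyl acetate | CC(=O)OCC1=C[C@H](O)[C@@]2([C@@H](O)/C=C(C)/C=C/C=C(\C)CC/C=C(/C)CO)O[C@H]2C1=O | target

**Step count and risks**

Total steps: 20. Longest linear sequence: 13 (steps 1–4, 6–9, 16–20).

Steps most likely to fail:

1. Step 6 (proposed new method). After the fluoride unmasking, the α′-enolate may undergo Favorskii-type contraction or intramolecular C-alkylation by the CH2Cl group before it equilibrates to the α-chloro enolate. The dioxanone α-centres may also epimerise before the aldol closure, which would erode the relay of configuration from C-1′. Fallback with known chemistry, setting out from 9 and 12: only the Lewis-acid Mukaiyama–Michael addition is run (HNTf2 cat., CH2Cl2, −78 °C, aqueous NaHCO3 work-up) and the chloro diketone F1 is isolated and purified. A separate intramolecular Darzens condensation of F1 (LiHMDS, THF, −78 → −20 °C; kinetic deprotonation of ClCH2, aldol addition, ring closure) then comes back to the route at 15.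

2. Step 18. The nucleophilic catalyst may not turn over at the hindered C-3, or base may remove the γ-proton at C-4, which would open the oxirane and aromatise the ring. Fallback, setting out from 34: α-iodination (I2, pyridine, CH2Cl2, 0 °C, dark) gives the α-iodoenone F2. Stille coupling of F2 with (tributylstannyl)methanol (Pd2(dba)3, AsPh3, CuI, DMF, rt) comes back to the route at 36.

3. Step 20. Acid may ionise the trienylic C-1′ carbinol or open the oxirane before the acetonide and the silyl ether are gone. Fallback, setting out from 19, where no triene is present yet: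
   - the acetonide is hydrolysed (80% aq. AcOH, rt) to the diol enal F3, which is silylated (Et3SiOTf, 2,6-lutidine, CH2Cl2, −78 °C) to the bis-triethylsilyl ether F4;
   - HWE olefination of F4 with 30 as in step 16 gives the triene ketone F5;
   - selenenylation as in step 17 gives the α-phenylselanyl ketone F6 and, after oxidation and elimination, the enone F7;
   - Morita–Baylis–Hillman reaction as in step 18 gives the alcohol F8, and acetylation as in step 19 gives the acetate F9;
   - global desilylation of F9 (HF·pyridine, pyridine, THF, 0 °C) comes back to the route at 39.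

Further compounds

F1 | step 6 | chloro diketone: trans-4,6-disubstituted 2,2-dimethyl-1,3-dioxan-5-one with a 4-chloro-3-oxobutyl chain on the future C-4 and CH2OTIPS on C-1′ | ClCC(=O)CC[C@H](O1)C(=O)[C@@H](OC1(C)C)CO[Si](C(C)C)(C(C)C)C(C)C
F2 | step 18 | 2-iodoenone from 34 | IC1=C[C@H](O3)[C@@]2([C@@H](OC3(C)C)/C=C(C)/C=C/C=C(\C)CC/C=C(/C)CO[Si](C)(C)C(C)(C)C)O[C@H]2C1=O
F3 | step 20 | diol enal (4-OH, 1′-OH free) | C1C[C@H](O)[C@@]2([C@@H](O)/C=C(C)/C=O)O[C@H]2C1=O
F4 | step 20 | bis-triethylsilyl ether of the diol enal | C1C[C@H](O[Si](CC)(CC)CC)[C@@]2([C@@H](O[Si](CC)(CC)CC)/C=C(C)/C=O)O[C@H]2C1=O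
F5 | step 20 | triene ketone, 4-OTES, 1′-OTES, 12′-OTBS | C1C[C@H](O[Si](CC)(CC)CC)[C@@]2([C@@H](O[Si](CC)(CC)CC)/C=C(C)/C=C/C=C(\C)CC/C=C(/C)CO[Si](C)(C)C(C)(C)C)O[C@H]2C1=O
F6 | step 20 | 2-(phenylselanyl) ketone from F5 | c1ccccc1[Se]C1C[C@H](O[Si](CC)(CC)CC)[C@@]2([C@@H](O[Si](CC)(CC)CC)/C=C(C)/C=C/C=C(\C)CC/C=C(/C)CO[Si](C)(C)C(C)(C)C)O[C@H]2C1=O
F7 | step 20 | enone, 4-OTES, 1′-OTES, 12′-OTBS | C1=C[C@H](O[Si](CC)(CC)CC)[C@@]2([C@@H](O[Si](CC)(CC)CC)/C=C(C)/C=C/C=C(\C)CC/C=C(/C)CO[Si](C)(C)C(C)(C)C)O[C@H]2C1=O
F8 | step 20 | 2-(hydroxymethyl)enone, 4-OTES, 1′-OTES, 12′-OTBS | OCC1=C[C@H](O[Si](CC)(CC)CC)[C@@]2([C@@H](O[Si](CC)(CC)CC)/C=C(C)/C=C/C=C(\C)CC/C=C(/C)CO[Si](C)(C)C(C)(C)C)O[C@H]2C1=O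
F9 | step 20 | 2-(acetoxymethyl)enone, 4-OTES, 1′-OTES, 12′-OTBS | CC(=O)OCC1=C[C@H](O[Si](CC)(CC)CC)[C@@]2([C@@H](O[Si](CC)(CC)CC)/C=C(C)/C=C/C=C(\C)CC/C=C(/C)CO[Si](C)(C)C(C)(C)C)O[C@H]2C1=O
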